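In a one-step world the fraction left falls on one time constant; I wanted the same handle here, where the impurity's step has starting material on its left-hand side and none of the isomers.

    starting material ⇌ isomer of the product A (K1 = 2.4, k1 = 9.15 × 10⁻⁵ s⁻¹)
    starting material ⇌ third isomer (K2 = 1.71, k2 = 6.46 × 10⁻⁵ s⁻¹)
    starting material + protic impurity → quenched substrate (k3 = 0.0185 M⁻¹ s⁻¹)
    target ⇌ isomer of the product B (K4 = 12, k4 = 0.00174 s⁻¹)
    starting material ⇌ target (K5 = 0.337, k5 = 0.00150 s⁻¹)

common to all: starting material 0.020 M; time 10 h
- Saturday's: protic impurity 6.00 mM
- Monday's: protic impurity 18.0 mM

- which of these there is most of at the end, counted by the starting material in it, Saturday's (isomer of the product A / third isomer / starting material / isomer of the product B)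
- which of these there is most of at the end, counted by the starting material in it, Monday's (isomer of the product A / third isomer / starting material / isomer of the product B)
- amount of the one of these that there is most of at the end, in percent of the starting material charged, Saturday's
- amount of the one of these that there is most of at the end, in percent of the starting material charged, Monday's

My decision was whether Monday's charge could go in with its impurity as it stood or had to be brought down to Saturday's level first. Let the pool P be the unquenched forms: starting material, target and the isomers of the products A and B, plus the third isomer. At equilibrium each unit of starting material stands beside 2.4 of isomer of the product A, 1.71 of third isomer, 0.337 of target and 4.04 of isomer of the product B. I call f = 10.5% the exposed share, the part of the pool standing as free starting material. Isomer of the product B holds g = 42.6% of the pool, and its 4.04 is more than any other form's.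

This pre-equilibrium is fair for the fast steps because, for Monday's, the relaxation half-life of target and isomer of the product B, 0.102 h, is far shorter than the quench time 1/(k f H), which is 7.92 h; here k is the quench constant and H the impurity. The isomer of the product A and the third isomer have forward half-lives of 2.1 h and 3.0 h, under the run time, so I counted them as filled, which is the rough part.

Now the fraction left. Each quench removes one unit of P and one of H, so their difference D stays as charged, and P/H grows as exp(k f D t). For Saturday's that ratio reaches 8.90, leaving 78.9% of the charge in the pool. For Monday's it reaches 1.28, leaving 45.9%. Multiplying by g, I expected 33.6% of isomer of the product B on Saturday's and 19.6% on Monday's, a ratio of 0.583, so I decided to bring Monday's impurity down first.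

The forecast chose isomer of the product B for Saturday's and isomer of the product B for Monday's, at 32.5% and 15%, saying: “B stays the largest of the four in both runs”. We named the same isomer, but its Monday's figure is lower than mine.

The simulation gave isomer of the product B at 34.2% in Saturday's and isomer of the product B at 18.3% in Monday's. In Monday's the two fast steps relaxed with half-lives of 1.94 min and 0.102 h, and the quench had 54% of its turnover up to 10 h behind it after 1.00 h; at 10.0 h, with 35.6% of the impurity left, starting material stood at 9.11% of the pool, against f of 10.5%. In Saturday's at 100 h, with the impurity at 0%, g of the unquenched charge comes to 29.8%, and isomer of the product B stood at 29.8%.

(All constants stand for no real mixture; no experiment stands behind them.)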